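**Retrosynthetic overview**

1. Numbering: spiro[5.5]undecane with ring B = C1–C5 (C3 the carbinol carbon, C4 the CHBr carbon, C5 the methylene between C4 and C6), spiro atom C6, and ring A = C7–C11 (C7 CMe2, C8 CHBr, C11 C=CH2).
2. Feature used: ring B is attached to ring A only through C6. C1 and C5 can therefore both come from the formyl carbons of a ring A 1,1-dicarbaldehyde and C2–C3–C4 from a 3-oxopentanedioate, with C1=C2 and C4=C5 made in one [3+3] double Knoevenagel annulation.
3. Ring A is made first: a catalyst-controlled bromonium cyclisation of geranyl acetate sets C8 (S) and delivers the gem-dimethyl and exocyclic methylene groups. C6 is then turned into a bis(formyl) carbon by hydroxymethylation, Cannizzaro reduction and oxidation.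
4. Ring B is made second, as a spiro cross-conjugated dienone diester in which C6 is still non-stereogenic. Conjugate reduction and deallylative decarboxylation strip it to the C3 ketone.
5. C6, C4 and C3 are set last: a chiral lithium amide selects the axial C4 proton (fixing C6), bromination of the enol silane gives the equatorial C4 bromide, and axial methyl delivery to C3 completes the trans bromohydrin.

Key step: step 7

Remark: the annulation partner carries allyl instead of methyl esters (a spectator change) so that the ester groups can be removed at neutral pH in the presence of the exocyclic alkene and the secondary bromide.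
Remark: the amide enantiomer in step 10 is assigned by transferring to the ring B chair the sense recalled for 4-tert-butylcyclohexanone, where the (R,R)-amide is taken to give the (S)-enol silane. On that basis the (S,S)-amide is chosen here; the (R,R)-amide would be used instead if a model run showed the opposite sense.

**Route**

Step 1
Reactants: 1 geranyl acetate [(2E)-3,7-dimethylocta-2,6-dien-1-yl acetate]
Product: 2 [(1R,3S)-3-bromo-2,2-dimethyl-6-methylidenecyclohexyl]methyl acetate
Conditions: 1,3-dibromo-5,5-dimethylhydantoin (0.55 equiv), 1,1'-bi-2-naphthol-derived chiral thiophosphoramide Lewis base catalyst (10 mol%, the enantiomer giving the 3S bromide), toluene/CH2Cl2, −90 °C; chromatography on AgNO3-impregnated silica to remove endocyclic alkene isomers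
Reagents that add atoms: 1,3-dibromo-5,5-dimethylhydantoin, CC1(C)N(Br)C(=O)N(Br)C1=O
Why: Catalytic enantioselective bromonium-initiated polyene cyclisation, in which the chiral Lewis base–bromine complex should deliver Br+ to one face of the electron-rich 6,7-alkene (the 2,3-alkene is deactivated by the allylic acetate), the 2,3-alkene closes ring A through a chair with Br and CH2OAc both equatorial, and the tertiary cation loses a methyl proton to give the exocyclic alkene, so that C3 (S) is set by the catalyst and C1 (R, cis to Br) by the chair and the E geometry of the alkene.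

Step 2
Reactants: 2 [(1R,3S)-3-bromo-2,2-dimethyl-6-methylidenecyclohexyl]methyl acetate
Product: 3 [(1R,3S)-3-bromo-2,2-dimethyl-6-methylidenecyclohexyl]methanol
Conditions: K2CO3 (0.2 equiv), MeOH, 0 °C to rt
Reagents that add atoms: none
Why: Base-catalysed methanolysis of a primary acetate, to which the hindered equatorial neopentyl bromide (no antiperiplanar hydrogen) should be inert, and which touches no stereocentre.

Step 3
Reactants: 3 [(1R,3S)-3-bromo-2,2-dimethyl-6-methylidenecyclohexyl]methanol
Product: 4 (1R,3S)-3-bromo-2,2-dimethyl-6-methylidenecyclohexane-1-carbaldehyde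
Conditions: Dess–Martin periodinane (1.2 equiv), NaHCO3, CH2Cl2, 0 °C; used at once
Reagents that add atoms: none
Why: Dess–Martin oxidation of a primary alcohol under buffered, non-basic conditions should give the β,γ-unsaturated aldehyde without over-oxidation or migration of the alkene into conjugation, and the configuration at C1 is of no consequence because C1 loses its stereogenicity in step 4.

Step 4
Reactants: 4 (1R,3S)-3-bromo-2,2-dimethyl-6-methylidenecyclohexane-1-carbaldehyde; 5 formaldehyde
Product: 7 [(3S)-3-bromo-2,2-dimethyl-6-methylidenecyclohexane-1,1-diyl]dimethanol, via hydroxymethyl aldehyde 6 (not isolated)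
Conditions: 37% aq. formaldehyde (5 equiv), KOH (1.5 equiv), MeOH/H2O, 0 °C to 50 °C
Reagents that add atoms: none
Why: Tollens condensation, in which hydroxide forms the dienolate of 4, this adds to formaldehyde at the α-carbon C1 (deconjugative aldol giving 6), and the now non-enolisable aldehyde is reduced by a second formaldehyde through crossed Cannizzaro hydride transfer, C1 ending with two identical CH2OH groups so that no new stereocentre arises.

Step 5
Reactants: 7 [(3S)-3-bromo-2,2-dimethyl-6-methylidenecyclohexane-1,1-diyl]dimethanol
Product: 8 (3S)-3-bromo-2,2-dimethyl-6-methylidenecyclohexane-1,1-dicarbaldehyde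
Conditions: Dess–Martin periodinane (2.4 equiv), pyridine, CH2Cl2, 0 °C to rt; non-aqueous work-up (pentane, filtration), used crude
Reagents that add atoms: none
Why: Double Dess–Martin oxidation of a 2,2-disubstituted propane-1,3-diol to the non-enolisable malonaldehyde under buffered anhydrous conditions, with a non-aqueous work-up that should avoid hydrate formation and base-induced deformylation, and without forming a stereocentre.

Step 6
Reactants: 9 dimethyl 3-oxopentanedioate; 10 prop-2-en-1-ol (allyl alcohol)
Product: 12 bis(prop-2-en-1-yl) 3-oxopentanedioate, via mixed methyl allyl ester 11 (not isolated)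
Conditions: allyl alcohol (10 equiv), DMAP (10 mol%), toluene, reflux through a Soxhlet thimble of 4 Å molecular sieves to trap MeOH
Reagents that add atoms: prop-2-en-1-ol (second equivalent of 10), C=CCO
Why: Amine-catalysed transesterification of a β-keto ester, which proceeds through the acylketene at each ester group in turn, so that two equivalents of allyl alcohol are taken up (the first giving 11, the second giving 12) and two equivalents of methanol are released and removed to drive the exchange.

Step 7
Reactants: 8 (3S)-3-bromo-2,2-dimethyl-6-methylidenecyclohexane-1,1-dicarbaldehyde; 12 bis(prop-2-en-1-yl) 3-oxopentanedioate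
Product: 14 bis(prop-2-en-1-yl) (8S)-8-bromo-7,7-dimethyl-11-methylidene-3-oxospiro[5.5]undeca-1,4-diene-2,4-dicarboxylate, via alkylidene keto ester 13 (not isolated)
Conditions: TiCl4 (4 equiv), pyridine (8 equiv), THF, 0 °C to rt, 0.02 M
Reagents that add atoms: none
Why: TiCl4 and pyridine generate the titanium enolate of 12, which adds to one Lewis acid-activated formyl group of 8 and eliminates to the alkylidene keto ester 13 (C1=C2). Reversible conjugate addition of chloride or pyridine equilibrates the alkene geometry of 13, so that the second active methylene reaches the remaining formyl group and closes ring B by a 6-(enolendo)-exo-trig aldol addition followed by dehydration (C4=C5). The closest known reactions are the Knoevenagel condensation of hindered aldehydes with β-keto esters under titanium tetrachloride and pyridine and the double Knoevenagel annulation of dialdehydes with 3-oxopentanedioates. No stereocentre is formed, because both formyl groups are consumed, C6 stays non-stereogenic and C8 is not touched. The step needs chemoselectivity for double condensation over retro-Claisen deformylation and oligomerisation, and this is secured by the absence of nucleophilic amine, alkoxide or hydroxide, by the non-enolisable dialdehyde and by dilution. The dienone cannot aromatise because C6 is quaternary, and its β-carbons C1 and C5 are neopentyl, which should protect it from further conjugate addition.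

Step 8
Reactants: 14 bis(prop-2-en-1-yl) (8S)-8-bromo-7,7-dimethyl-11-methylidene-3-oxospiro[5.5]undeca-1,4-diene-2,4-dicarboxylate
Product: 16 bis(prop-2-en-1-yl) (8S)-8-bromo-7,7-dimethyl-11-methylidene-3-oxospiro[5.5]undecane-2,4-dicarboxylate, via monoreduced enone 15 (not isolated)
Conditions: Hantzsch ester (diethyl 2,6-dimethyl-1,4-dihydropyridine-3,5-dicarboxylate, 2.4 equiv), toluene, 70 °C
Reagents that add atoms: none
Why: Transfer hydrogenation of doubly activated alkenes by Hantzsch ester, in which hydride should be delivered to the β-carbons C1 and C5 of the two alkylidene β-keto ester units while the isolated exocyclic alkene, the allyl esters and the C–Br bond are not reduced, the new centres C2 and C4 being epimerisable and removed in step 9.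

Step 9
Reactants: 16 bis(prop-2-en-1-yl) (8S)-8-bromo-7,7-dimethyl-11-methylidene-3-oxospiro[5.5]undecane-2,4-dicarboxylate
Product: 18 (8S)-8-bromo-7,7-dimethyl-11-methylidenespiro[5.5]undecan-3-one, via keto diacid 17 (not isolated)
Conditions: Pd(PPh3)4 (5 mol%), morpholine (3 equiv), THF, rt; then pH 5 phosphate buffer, 40 °C
Reagents that add atoms: none
Why: Tsuji–Trost deallylation, in which zerovalent palladium ionises both allyl esters, morpholine captures the allyl fragments and the β-keto diacid 17 loses two molecules of CO2 through the usual six-membered transition state, all near neutral pH so that the exocyclic alkene should not migrate and the unactivated secondary bromide should not react, C6 becoming non-stereogenic again.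

Step 10
Reactants: 18 (8S)-8-bromo-7,7-dimethyl-11-methylidenespiro[5.5]undecan-3-one
Product: 19 {[(6R,8S)-8-bromo-7,7-dimethyl-11-methylidenespiro[5.5]undec-3-en-3-yl]oxy}trimethylsilane
Conditions: lithium bis[(S)-1-phenylethyl]amide (1.2 equiv, from the amine and n-BuLi), TMSCl (5 equiv, present from the start), THF, −100 °C to −78 °C; Et3N, pentane work-up, used crude
Reagents that add atoms: chlorotrimethylsilane, C[Si](C)(C)Cl
Why: Asymmetric deprotonation of a conformationally biased 4,4-disubstituted cyclohexanone by a chiral lithium amide with in situ silylation, in which the amide should remove only one of the two axial α-protons of the ring B chair (C7 equatorial, C11 axial), here H-4, so that the enol double bond is placed at C3=C4 and C6 becomes a stereocentre (R) under reagent control, the remote C8 centre exerting no useful bias.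

Step 11
Reactants: 19 {[(6R,8S)-8-bromo-7,7-dimethyl-11-methylidenespiro[5.5]undec-3-en-3-yl]oxy}trimethylsilane
Product: 20 (4R,6R,8S)-4,8-dibromo-7,7-dimethyl-11-methylidenespiro[5.5]undecan-3-one
Conditions: NBS (1.05 equiv), NaHCO3, THF, −78 °C to −30 °C
Reagents that add atoms: N-bromosuccinimide, O=C1CCC(=O)N1Br
Why: Electrophilic bromination of a silyl enol ether, which is far more nucleophilic than the hindered 1,1-disubstituted alkene, with bromine expected to enter C4 on the face away from the axial C11 substituent of C6 and so give the equatorial (4R) bromide, which should also be the thermodynamic epimer.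

Step 12
Reactants: 20 (4R,6R,8S)-4,8-dibromo-7,7-dimethyl-11-methylidenespiro[5.5]undecan-3-one
Product: 21 (3R,4R,6R,8S)-4,8-dibromo-3,7,7-trimethyl-11-methylidenespiro[5.5]undecan-3-ol
Conditions: methylaluminium bis(2,6-di-tert-butyl-4-methylphenoxide) (3 equiv), toluene, −78 °C; then MeLi (3 equiv, Et2O), −78 °C; aq. NH4Cl at −78 °C; chromatography to remove the diastereomer that stems from C2 deprotonation in step 10
Reagents that add atoms: methyllithium, [Li]C
Why: Amphiphilic carbonyl alkylation, in which the bulky aluminium Lewis acid binds the carbonyl oxygen from the open equatorial side and activates it, so that methyllithium should add along the axial trajectory and give the axial methyl and equatorial hydroxyl at C3 (R), trans to the equatorial C4 bromine, the trans-diequatorial bromo alkoxide being unable to close to an epoxide at −78 °C.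

**Compound list**

1 | geranyl acetate [(2E)-3,7-dimethylocta-2,6-dien-1-yl acetate] | CC(C)=CCC/C(C)=C/COC(C)=O | starting material
2 | [(1R,3S)-3-bromo-2,2-dimethyl-6-methylidenecyclohexyl]methyl acetate | C=C1CC[C@H](Br)C(C)(C)[C@@H]1COC(C)=O | intermediate
3 | [(1R,3S)-3-bromo-2,2-dimethyl-6-methylidenecyclohexyl]methanol | C=C1CC[C@H](Br)C(C)(C)[C@@H]1CO | intermediate
4 | (1R,3S)-3-bromo-2,2-dimethyl-6-methylidenecyclohexane-1-carbaldehyde | C=C1CC[C@H](Br)C(C)(C)[C@@H]1C=O | intermediate
5 | formaldehyde | C=O | starting material
6 | (3S)-3-bromo-1-(hydroxymethyl)-2,2-dimethyl-6-methylidenecyclohexane-1-carbaldehyde (both C1 epimers) | C=C1CC[C@H](Br)C(C)(C)C1(CO)C=O | intermediate (not isolated)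
7 | [(3S)-3-bromo-2,2-dimethyl-6-methylidenecyclohexane-1,1-diyl]dimethanol | C=C1CC[C@H](Br)C(C)(C)C1(CO)CO | intermediate
8 | (3S)-3-bromo-2,2-dimethyl-6-methylidenecyclohexane-1,1-dicarbaldehyde | C=C1CC[C@H](Br)C(C)(C)C1(C=O)C=O | intermediate
9 | dimethyl 3-oxopentanedioate | COC(=O)CC(=O)CC(=O)OC | starting material
10 | prop-2-en-1-ol (allyl alcohol) | C=CCO | starting material
11 | methyl prop-2-en-1-yl 3-oxopentanedioate | COC(=O)CC(=O)CC(=O)OCC=C | intermediate (not isolated)
12 | bis(prop-2-en-1-yl) 3-oxopentanedioate | C=CCOC(=O)CC(=O)CC(=O)OCC=C | intermediate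
13 | bis(prop-2-en-1-yl) 2-{[(3S)-3-bromo-1-formyl-2,2-dimethyl-6-methylidenecyclohexyl]methylidene}-3-oxopentanedioate (alkene isomers, both C1 epimers) | C=C1CC[C@H](Br)C(C)(C)C1(C=O)C=C(C(=O)OCC=C)C(=O)CC(=O)OCC=C | intermediate (not isolated)
14 | bis(prop-2-en-1-yl) (8S)-8-bromo-7,7-dimethyl-11-methylidene-3-oxospiro[5.5]undeca-1,4-diene-2,4-dicarboxylate | C=C1CC[C@H](Br)C(C)(C)C12C=C(C(=O)OCC=C)C(=O)C(C(=O)OCC=C)=C2 | intermediate
15 | bis(prop-2-en-1-yl) (8S)-8-bromo-7,7-dimethyl-11-methylidene-3-oxospiro[5.5]undec-1-ene-2,4-dicarboxylate (epimer mixture) | C=C1CC[C@H](Br)C(C)(C)C12CC(C(=O)OCC=C)C(=O)C(C(=O)OCC=C)=C2 | intermediate (not isolated)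
16 | bis(prop-2-en-1-yl) (8S)-8-bromo-7,7-dimethyl-11-methylidene-3-oxospiro[5.5]undecane-2,4-dicarboxylate (C2/C4 epimers, partly enolised) | C=C1CC[C@H](Br)C(C)(C)C12CC(C(=O)OCC=C)C(=O)C(C(=O)OCC=C)C2 | intermediate
17 | (8S)-8-bromo-7,7-dimethyl-11-methylidene-3-oxospiro[5.5]undecane-2,4-dicarboxylic acid (C2/C4 epimers) | C=C1CC[C@H](Br)C(C)(C)C12CC(C(=O)O)C(=O)C(C(=O)O)C2 | intermediate (not isolated)
18 | (8S)-8-bromo-7,7-dimethyl-11-methylidenespiro[5.5]undecan-3-one | C=C1CC[C@H](Br)C(C)(C)C12CCC(=O)CC2 | intermediate
19 | {[(6R,8S)-8-bromo-7,7-dimethyl-11-methylidenespiro[5.5]undec-3-en-3-yl]oxy}trimethylsilane | C=C1CC[C@H](Br)C(C)(C)[C@@]12CCC(O[Si](C)(C)C)=CC2 | intermediate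
20 | (4R,6R,8S)-4,8-dibromo-7,7-dimethyl-11-methylidenespiro[5.5]undecan-3-one | C=C1CC[C@H](Br)C(C)(C)[C@@]12CCC(=O)[C@H](Br)C2 | intermediate
21 | (3R,4R,6R,8S)-4,8-dibromo-3,7,7-trimethyl-11-methylidenespiro[5.5]undecan-3-ol (CNP0114057.1) | C=C1CC[C@H](Br)C(C)(C)[C@@]12CC[C@@](C)(O)[C@H](Br)C2 | target

**Step count and risks**

Total step count: 12. Longest linear sequence: 11 steps (1 to 21 through steps 1–5 and 7–12); step 6 is a one-step branch that joins at step 7.

Steps most likely to fail:

1. Step 7. Retro-Claisen loss of a formyl group from the hindered dialdehyde, or intermolecular condensation to oligomers and 1:2 adducts, may run faster than the ring-closing second condensation. The fallback sets out from 4 and comes back at 18. Base-catalysed Michael addition of 4 (through its dienolate, catalytic KOH in MeOH) to but-3-en-2-one should give the keto aldehyde (3S)-3-bromo-2,2-dimethyl-6-methylidene-1-(3-oxobutyl)cyclohexane-1-carbaldehyde F1. Intramolecular aldol condensation on warming (Robinson spiroannulation) should close ring B as the enone (8S)-8-bromo-7,7-dimethyl-11-methylidenespiro[5.5]undec-1-en-3-one F2. Conjugate reduction with [(Ph3P)CuH]6 in wet toluene then gives 18, in which the C6 configuration of F2 no longer matters.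

2. Step 1. Facial discrimination in the bromonium transfer may be incomplete, and the cation may lose a ring proton or be captured by the acetate instead of losing a methyl proton. The fallback sets out from 1 and comes back at 3. Racemic cyclisation of 1 with 2,4,4,6-tetrabromocyclohexa-2,5-dienone in MeNO2 should give 2 together with its enantiomer [(1S,3R)-3-bromo-2,2-dimethyl-6-methylidenecyclohexyl]methyl acetate F3. Methanolysis (K2CO3, MeOH) gives 3 and its enantiomer [(1S,3R)-3-bromo-2,2-dimethyl-6-methylidenecyclohexyl]methanol F4. Acylation with (1S)-camphanic chloride (pyridine, DMAP) gives two diastereomeric esters, separable by crystallisation or chromatography: from 3, [(1R,3S)-3-bromo-2,2-dimethyl-6-methylidenecyclohexyl]methyl (1S,4R)-4,7,7-trimethyl-3-oxo-2-oxabicyclo[2.2.1]heptane-1-carboxylate F5, and from F4, [(1S,3R)-3-bromo-2,2-dimethyl-6-methylidenecyclohexyl]methyl (1S,4R)-4,7,7-trimethyl-3-oxo-2-oxabicyclo[2.2.1]heptane-1-carboxylate F6. Methanolysis of F5 returns 3 as a single enantiomer.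

3. Step 12. Methyl may be delivered from the equatorial side (wrong C3 epimer), or the α-bromo ketone may suffer enolisation or bromine–lithium exchange. The fallback sets out from 19 and comes back at 21. Cleavage of 19 with MeLi (THF, 0 °C) to the lithium enolate and trapping with PhNTf2 should give (6R,8S)-8-bromo-7,7-dimethyl-11-methylidenespiro[5.5]undec-3-en-3-yl trifluoromethanesulfonate F7. Coupling with MeMgBr catalysed by Fe(acac)3 (THF/NMP, −20 °C) should give (6R,8S)-8-bromo-3,7,7-trimethyl-11-methylidenespiro[5.5]undec-3-ene F8. NBS in aqueous acetone at 0 °C should then add Br+ to the more electron-rich ring B alkene on the face away from the axial C11, and water should open the bromonium ion at tertiary C3 from the opposite face, giving 21.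

Further compounds
F1 | step 7 | (3S)-3-bromo-2,2-dimethyl-6-methylidene-1-(3-oxobutyl)cyclohexane-1-carbaldehyde (both C1 epimers) | C=C1CC[C@H](Br)C(C)(C)C1(C=O)CCC(C)=O
F2 | step 7 | (8S)-8-bromo-7,7-dimethyl-11-methylidenespiro[5.5]undec-1-en-3-one (both C6 epimers) | C=C1CC[C@H](Br)C(C)(C)C12C=CC(=O)CC2
F3 | step 1 | [(1S,3R)-3-bromo-2,2-dimethyl-6-methylidenecyclohexyl]methyl acetate | C=C1CC[C@@H](Br)C(C)(C)[C@H]1COC(C)=O
F4 | step 1 | [(1S,3R)-3-bromo-2,2-dimethyl-6-methylidenecyclohexyl]methanol | C=C1CC[C@@H](Br)C(C)(C)[C@H]1CO
F5 | step 1 | [(1R,3S)-3-bromo-2,2-dimethyl-6-methylidenecyclohexyl]methyl (1S,4R)-4,7,7-trimethyl-3-oxo-2-oxabicyclo[2.2.1]heptane-1-carboxylate | C=C1CC[C@H](Br)C(C)(C)[C@@H]1COC(=O)[C@@]12CC[C@@](C)(C(=O)O1)C2(C)C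
F6 | step 1 | [(1S,3R)-3-bromo-2,2-dimethyl-6-methylidenecyclohexyl]methyl (1S,4R)-4,7,7-trimethyl-3-oxo-2-oxabicyclo[2.2.1]heptane-1-carboxylate | C=C1CC[C@@H](Br)C(C)(C)[C@H]1COC(=O)[C@@]12CC[C@@](C)(C(=O)O1)C2(C)C
F7 | step 12 | (6R,8S)-8-bromo-7,7-dimethyl-11-methylidenespiro[5.5]undec-3-en-3-yl trifluoromethanesulfonate | C=C1CC[C@H](Br)C(C)(C)[C@@]12CCC(OS(=O)(=O)C(F)(F)F)=CC2
F8 | step 12 | (6R,8S)-8-bromo-3,7,7-trimethyl-11-methylidenespiro[5.5]undec-3-ene | C=C1CC[C@H](Br)C(C)(C)[C@@]12CCC(C)=CC2
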